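**Retrosynthetic overview**
1. The oxirane, the only ring of the target, is formed last by hydroxyl-directed epoxidation of the C10=C11 alkene of the fully deprotected diene.
2. C5–C6 (key step): electroreductive, magnesium-mediated aldol of a C6–C15 α-benzoyloxy ketone with a C1–C5 aldehyde; it sets C5 and C6 and removes the relay oxygen.
3. C8–C9: boron anti-aldol of a glycerate-derived α'-benzoyloxy ketone (C6–C8 with both CH2O arms) with a C9–C15 dienal; it sets C8 and C9.
4. The dienal comes from (R)-Roche ester (C12) by two Wittig olefinations, the ketone from methyl (S)-glycerate acetonide, the aldehyde from ethyl 3-oxopentanoate.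
5. Stereocontrol chain: glycerate centre → C8/C9 → C5/C6; Roche centre (C12) together with C9 → C10/C11.

Assumption: locants C1–C15 in the explanations are those of the target's main chain counted from the ethyl ketone end (C3 and C7 are the ketone carbons, C15 the propenyl methyl); all starting materials are taken as commercial, the (S)-glycerate acetonide ester being the one made from L-serine.

**Step 1**
Reactants: 1 methyl (2R)-3-hydroxy-2-methylpropanoate
Product: 2 methyl (2R)-3-[(tert-butyldiphenylsilyl)oxy]-2-methylpropanoate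
Conditions: tBuPh2SiCl, imidazole, DMF, 0 °C → rt
Reagents that add atoms: tert-butyl(chloro)diphenylsilane, CC(C)(C)[Si](Cl)(c1ccccc1)c1ccccc1
Why: Imidazole-promoted O-silylation (silyl ether protection) of the primary alcohol leaves the bought stereocentre, the future C12, untouched.

**Step 2**
Reactants: 2 methyl (2R)-3-[(tert-butyldiphenylsilyl)oxy]-2-methylpropanoate; 3 ethyl(triphenyl)phosphonium bromide
Product: 5 tert-butyl{[(2S,3Z)-2-methylpent-3-en-1-yl]oxy}diphenylsilane, via silyloxy aldehyde 4 (not isolated)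
Conditions: iBu2AlH, CH2Cl2, −78 °C, aq. potassium sodium tartrate; crude 4, 3, NaN(SiMe3)2, THF, −78 °C → rt
Reagents that add atoms: none
Why: Partial ester reduction followed by a salt-free Wittig olefination of the unstabilised ylide gives the (Z)-alkene through the kinetic cis-oxaphosphetane, and the α-stereocentre does not epimerise at −78 °C.

**Step 3**
Reactants: 5 tert-butyl{[(2S,3Z)-2-methylpent-3-en-1-yl]oxy}diphenylsilane
Product: 6 (2S,3Z)-2-methylpent-3-en-1-ol
Conditions: Bu4NF, THF, 0 °C → rt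
Reagents that add atoms: none
Why: Fluoride-driven desilylation frees the primary alcohol without touching the stereocentre or the (Z)-alkene.

**Step 4**
Reactants: 6 (2S,3Z)-2-methylpent-3-en-1-ol; 7 2-(triphenyl-λ5-phosphanylidene)propanal
Product: 9 (2E,4S,5Z)-2,4-dimethylhepta-2,5-dienal, via (2S,3Z)-2-methylpent-3-enal 8 (not isolated)
Conditions: Dess–Martin periodinane, NaHCO3, CH2Cl2, 0 °C; crude 8, 7, PhMe, 80 °C
Reagents that add atoms: none
Why: Buffered Dess–Martin oxidation and immediate Wittig olefination with the stabilised formyl ylide give the (E)-trisubstituted enal (thermodynamic selectivity of stabilised ylides) before the β,γ-unsaturated aldehyde can epimerise or move into conjugation.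

**Step 5**
Reactants: 10 methyl (4S)-2,2-dimethyl-1,3-dioxolane-4-carboxylate
Product: 11 (4S)-N-methoxy-N,2,2-trimethyl-1,3-dioxolane-4-carboxamide
Conditions: MeNH(OMe)·HCl, iPrMgCl, THF, −20 °C
Reagents that add atoms: N,O-dimethylhydroxylamine hydrochloride, CNOC.Cl
Why: Aminolysis of the ester by the chloromagnesium amide (Weinreb amide synthesis) runs at low temperature without enolising the α-alkoxy stereocentre.

**Step 6**
Reactants: 11 (4S)-N-methoxy-N,2,2-trimethyl-1,3-dioxolane-4-carboxamide; 12 ethenylmagnesium bromide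
Product: 14 1-[(4S)-2,2-dimethyl-1,3-dioxolan-4-yl]-3-[(4-methoxyphenyl)methoxy]propan-1-one, via vinyl ketone 13 (not isolated)
Conditions: CH2=CHMgBr, THF, −78 → 0 °C, cold aq. HCl quench; crude 13, 4-MeOC6H4CH2OH, PMe3 (10 mol%), THF, 0 °C
Reagents that add atoms: (4-methoxyphenyl)methanol, COc1ccc(CO)cc1
Why: Grignard addition to the Weinreb amide stops at the ketone through the chelated tetrahedral intermediate, and phosphine-catalysed oxa-Michael addition of the benzylic alcohol to the vinyl ketone then gives the β-alkoxyethyl ketone without a β-alkoxy organometallic.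

**Step 7**
Reactants: 14 1-[(4S)-2,2-dimethyl-1,3-dioxolan-4-yl]-3-[(4-methoxyphenyl)methoxy]propan-1-one
Product: 15 (2S)-1,2-dihydroxy-5-[(4-methoxyphenyl)methoxy]pentan-3-one
Conditions: AcOH/H2O (4:1), 40 °C
Reagents that add atoms: none
Why: Mild acid hydrolysis of the isopropylidene acetal leaves the benzylic ether and the α-hydroxy ketone stereocentre intact.

**Step 8**
Reactants: 15 (2S)-1,2-dihydroxy-5-[(4-methoxyphenyl)methoxy]pentan-3-one
Product: 17 (2S)-1-[(tert-butyldimethylsilyl)oxy]-5-[(4-methoxyphenyl)methoxy]-3-oxopentan-2-yl benzoate, via mono-silyl ether 16 (not isolated)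
Conditions: tBuMe2SiCl, imidazole, CH2Cl2, −20 °C; then BzCl, Et3N, DMAP (cat.), 0 °C
Reagents that add atoms: tert-butyl(chloro)dimethylsilane, CC(C)(C)[Si](C)(C)Cl; benzoyl chloride, O=C(Cl)c1ccccc1
Why: The primary hydroxyl is silylated selectively on steric grounds and the remaining secondary hydroxyl is then acylated (DMAP-catalysed esterification), neither event touching the stereocentre.

**Step 9**
Reactants: 18 ethyl 3-oxopentanoate
Product: 19 ethyl 2-(2-ethyl-1,3-dioxolan-2-yl)acetate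
Conditions: HOCH2CH2OH, TsOH (cat.), PhMe, reflux, Dean–Stark
Reagents that add atoms: ethane-1,2-diol, OCCO
Why: Acid-catalysed ketalisation with azeotropic removal of water masks the ketone as its dioxolane.

**Step 10**
Reactants: 19 ethyl 2-(2-ethyl-1,3-dioxolan-2-yl)acetate
Product: 20 2-(2-ethyl-1,3-dioxolan-2-yl)acetaldehyde
Conditions: iBu2AlH, CH2Cl2, −78 °C
Reagents that add atoms: none
Why: Low-temperature partial reduction of the ester stops at the aluminium hemiacetal, which releases the aldehyde on work-up.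

**Step 11**
Reactants: 17 (2S)-1-[(tert-butyldimethylsilyl)oxy]-5-[(4-methoxyphenyl)methoxy]-3-oxopentan-2-yl benzoate; 9 (2E,4S,5Z)-2,4-dimethylhepta-2,5-dienal
Product: 22 (2S,4R,5S,6E,8S,9Z)-1-[(tert-butyldimethylsilyl)oxy]-5-hydroxy-4-{[(4-methoxyphenyl)methoxy]methyl}-6,8-dimethyl-3-oxoundeca-6,9-dien-2-yl benzoate, via enol dicyclohexylborinate 21 (not isolated)
Conditions: (c-C6H11)2BCl, Me2NEt, Et2O, −78 → 0 °C; 9, −78 → −25 °C; H2O2, MeOH, pH 7 buffer
Reagents that add atoms: none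
Why: The (E)-enol borinate formed on the CH2 side of the α'-benzoyloxy ketone reacts through a chair Zimmerman–Traxler transition state (Paterson anti-aldol of α-acyloxy ketones) in which the bought benzoyloxy stereocentre keeps its C–H in the enolate plane and its benzoate on the side of the incoming aldehyde, so the 8,9-anti adduct of (8R,9S) configuration is formed.

**Step 12**
Reactants: 22 (2S,4R,5S,6E,8S,9Z)-1-[(tert-butyldimethylsilyl)oxy]-5-hydroxy-4-{[(4-methoxyphenyl)methoxy]methyl}-6,8-dimethyl-3-oxoundeca-6,9-dien-2-yl benzoate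
Product: 23 (2S,4R,5S,6E,8S,9Z)-1-[(tert-butyldimethylsilyl)oxy]-4-{[(4-methoxyphenyl)methoxy]methyl}-6,8-dimethyl-3-oxo-5-[(triethylsilyl)oxy]undeca-6,9-dien-2-yl benzoate
Conditions: Et3SiOTf, 2,6-lutidine, CH2Cl2, −78 °C
Reagents that add atoms: triethylsilyl trifluoromethanesulfonate, CC[Si](CC)(CC)OS(=O)(=O)C(F)(F)F
Why: Silyl triflate silylation of the hindered secondary hydroxyl at −78 °C protects the aldol against retro-aldol cleavage in the next step.

**Step 13**
Reactants: 23 (2S,4R,5S,6E,8S,9Z)-1-[(tert-butyldimethylsilyl)oxy]-4-{[(4-methoxyphenyl)methoxy]methyl}-6,8-dimethyl-3-oxo-5-[(triethylsilyl)oxy]undeca-6,9-dien-2-yl benzoate; 20 2-(2-ethyl-1,3-dioxolan-2-yl)acetaldehyde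
Product: 25 (2S,3R,5R,6S,7E,9S,10Z)-3-{[(tert-butyldimethylsilyl)oxy]methyl}-1-(2-ethyl-1,3-dioxolan-2-yl)-2-hydroxy-5-{[(4-methoxyphenyl)methoxy]methyl}-7,9-dimethyl-6-[(triethylsilyl)oxy]dodeca-7,10-dien-4-one, via magnesium enolate 24 (not isolated)
Conditions: undivided cell, Mg anode, glassy-carbon cathode, Bu4NBF4 (0.1 M), THF/DMF (4:1), −40 °C, constant current, 2.2 F mol−1, 20 (2 equiv) present; aq. NH4Cl
Reagents that add atoms: none
Why: Proposed new method: cathodic two-electron reduction of the α-benzoyloxy ketone expels benzoate and, with the magnesium ions released by the sacrificial anode, gives regiospecifically the (Z)-magnesium enolate chelated to the neighbouring 4-methoxybenzyl ether oxygen, which adds to the aldehyde through a chair transition state on the face opposite the C9 branch and so gives the 5,6-syn aldol of (5S,6R) configuration while erasing the relay stereocentre; the closest known reactions are the electroreductive Reformatsky coupling of α-halo carbonyl compounds at sacrificial magnesium or zinc anodes, the SmI2 cleavage of α-acyloxy ketones and the chelation-controlled syn-aldol of enolates made with Sn(OTf)2.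

**Step 14**
Reactants: 25 (2S,3R,5R,6S,7E,9S,10Z)-3-{[(tert-butyldimethylsilyl)oxy]methyl}-1-(2-ethyl-1,3-dioxolan-2-yl)-2-hydroxy-5-{[(4-methoxyphenyl)methoxy]methyl}-7,9-dimethyl-6-[(triethylsilyl)oxy]dodeca-7,10-dien-4-one
Product: 26 (2S,3R,5R,6S,7E,9S,10Z)-3-{[(tert-butyldimethylsilyl)oxy]methyl}-1-(2-ethyl-1,3-dioxolan-2-yl)-2-hydroxy-5-(hydroxymethyl)-7,9-dimethyl-6-[(triethylsilyl)oxy]dodeca-7,10-dien-4-one
Conditions: DDQ, CH2Cl2/pH 7 buffer (10:1), 0 °C
Reagents that add atoms: none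
Why: Oxidative cleavage of the electron-rich 4-methoxybenzyl ether (hydride abstraction, then hydrolysis of the oxocarbenium ion) outpaces oxidation of the skipped diene at 0 °C.

**Step 15**
Reactants: 26 (2S,3R,5R,6S,7E,9S,10Z)-3-{[(tert-butyldimethylsilyl)oxy]methyl}-1-(2-ethyl-1,3-dioxolan-2-yl)-2-hydroxy-5-(hydroxymethyl)-7,9-dimethyl-6-[(triethylsilyl)oxy]dodeca-7,10-dien-4-one
Product: 27 (5S,6R,8R,9S,10E,12S,13Z)-5,9-dihydroxy-6,8-bis(hydroxymethyl)-10,12-dimethylpentadeca-10,13-diene-3,7-dione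
Conditions: aq. HF (48%), MeCN, 0 °C → rt
Reagents that add atoms: water, O
Why: Aqueous HF removes both silyl ethers (Si–F bond formation) and hydrolyses the dioxolane (acetal hydrolysis) in one operation, before the acid-sensitive epoxide exists.

**Step 16**
Reactants: 27 (5S,6R,8R,9S,10E,12S,13Z)-5,9-dihydroxy-6,8-bis(hydroxymethyl)-10,12-dimethylpentadeca-10,13-diene-3,7-dione
Product: 28 (5S,6R,8R,9S,10R,11R,12S,13Z)-10,11-epoxy-5,9-dihydroxy-6,8-bis(hydroxymethyl)-10,12-dimethylpentadec-13-ene-3,7-dione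
Conditions: mCPBA, NaHCO3, CH2Cl2, −20 °C
Reagents that add atoms: 3-chloroperoxybenzoic acid, O=C(OO)c1cccc(Cl)c1
Why: In this hydroxyl-directed Prilezhaev epoxidation the electron-rich trisubstituted alkene reacts before the (Z)-disubstituted one, and the peracid, hydrogen-bonded to the C9 hydroxyl, attacks the face opposite the (Z)-propenyl group of the A(1,3)-locked C12 centre, which sets (10R,11R) with the epoxide threo to C9–OH and syn to the C12 methyl.

**Compound list**
1 | methyl (2R)-3-hydroxy-2-methylpropanoate | COC(=O)[C@H](C)CO | starting material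
2 | methyl (2R)-3-[(tert-butyldiphenylsilyl)oxy]-2-methylpropanoate | COC(=O)[C@H](C)CO[Si](c1ccccc1)(c1ccccc1)C(C)(C)C | intermediate
3 | ethyl(triphenyl)phosphonium bromide | CC[P+](c1ccccc1)(c1ccccc1)c1ccccc1.[Br-] | starting material
4 | (2R)-3-[(tert-butyldiphenylsilyl)oxy]-2-methylpropanal | O=C[C@H](C)CO[Si](c1ccccc1)(c1ccccc1)C(C)(C)C | intermediate
5 | tert-butyl{[(2S,3Z)-2-methylpent-3-en-1-yl]oxy}diphenylsilane | C/C=C\[C@H](C)CO[Si](c1ccccc1)(c1ccccc1)C(C)(C)C | intermediate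
6 | (2S,3Z)-2-methylpent-3-en-1-ol | C/C=C\[C@H](C)CO | intermediate
7 | 2-(triphenyl-λ5-phosphanylidene)propanal | CC(C=O)=P(c1ccccc1)(c1ccccc1)c1ccccc1 | starting material
8 | (2S,3Z)-2-methylpent-3-enal | C/C=C\[C@H](C)C=O | intermediate
9 | (2E,4S,5Z)-2,4-dimethylhepta-2,5-dienal | C/C=C\[C@H](C)/C=C(\C)C=O | intermediate
10 | methyl (4S)-2,2-dimethyl-1,3-dioxolane-4-carboxylate | COC(=O)[C@@H]1COC(C)(C)O1 | starting material
11 | (4S)-N-methoxy-N,2,2-trimethyl-1,3-dioxolane-4-carboxamide | CON(C)C(=O)[C@@H]1COC(C)(C)O1 | intermediate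
12 | ethenylmagnesium bromide | C=C[Mg]Br | starting material
13 | 1-[(4S)-2,2-dimethyl-1,3-dioxolan-4-yl]prop-2-en-1-one | C=CC(=O)[C@@H]1COC(C)(C)O1 | intermediate
14 | 1-[(4S)-2,2-dimethyl-1,3-dioxolan-4-yl]-3-[(4-methoxyphenyl)methoxy]propan-1-one | COc1ccc(COCCC(=O)[C@@H]2COC(C)(C)O2)cc1 | intermediate
15 | (2S)-1,2-dihydroxy-5-[(4-methoxyphenyl)methoxy]pentan-3-one | COc1ccc(COCCC(=O)[C@@H](O)CO)cc1 | intermediate
16 | (2S)-1-[(tert-butyldimethylsilyl)oxy]-2-hydroxy-5-[(4-methoxyphenyl)methoxy]pentan-3-one | COc1ccc(COCCC(=O)[C@@H](O)CO[Si](C)(C)C(C)(C)C)cc1 | intermediate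
17 | (2S)-1-[(tert-butyldimethylsilyl)oxy]-5-[(4-methoxyphenyl)methoxy]-3-oxopentan-2-yl benzoate | COc1ccc(COCCC(=O)[C@@H](OC(=O)c2ccccc2)CO[Si](C)(C)C(C)(C)C)cc1 | intermediate
18 | ethyl 3-oxopentanoate | CCOC(=O)CC(=O)CC | starting material
19 | ethyl 2-(2-ethyl-1,3-dioxolan-2-yl)acetate | CCOC(=O)CC1(CC)OCCO1 | intermediate
20 | 2-(2-ethyl-1,3-dioxolan-2-yl)acetaldehyde | CCC1(CC=O)OCCO1 | intermediate
21 | (2S,3E)-1-[(tert-butyldimethylsilyl)oxy]-3-[(dicyclohexylboranyl)oxy]-5-[(4-methoxyphenyl)methoxy]pent-3-en-2-yl benzoate | COc1ccc(COC/C=C(/OB(C2CCCCC2)C2CCCCC2)[C@@H](OC(=O)c2ccccc2)CO[Si](C)(C)C(C)(C)C)cc1 | intermediate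
22 | (2S,4R,5S,6E,8S,9Z)-1-[(tert-butyldimethylsilyl)oxy]-5-hydroxy-4-{[(4-methoxyphenyl)methoxy]methyl}-6,8-dimethyl-3-oxoundeca-6,9-dien-2-yl benzoate | C/C=C\[C@H](C)/C=C(\C)[C@@H](O)[C@@H](COCc1ccc(OC)cc1)C(=O)[C@H](CO[Si](C)(C)C(C)(C)C)OC(=O)c1ccccc1 | intermediate
23 | (2S,4R,5S,6E,8S,9Z)-1-[(tert-butyldimethylsilyl)oxy]-4-{[(4-methoxyphenyl)methoxy]methyl}-6,8-dimethyl-3-oxo-5-[(triethylsilyl)oxy]undeca-6,9-dien-2-yl benzoate | C/C=C\[C@H](C)/C=C(\C)[C@@H](O[Si](CC)(CC)CC)[C@@H](COCc1ccc(OC)cc1)C(=O)[C@H](CO[Si](C)(C)C(C)(C)C)OC(=O)c1ccccc1 | intermediate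
24 | {[(2Z,4R,5S,6E,8S,9Z)-1-[(tert-butyldimethylsilyl)oxy]-4-{[(4-methoxyphenyl)methoxy]methyl}-6,8-dimethyl-5-[(triethylsilyl)oxy]undeca-2,6,9-trien-3-yl]oxy}magnesium benzoate | C/C=C\[C@H](C)/C=C(\C)[C@@H](O[Si](CC)(CC)CC)[C@@H](COCc1ccc(OC)cc1)/C(O[Mg]OC(=O)c1ccccc1)=C/CO[Si](C)(C)C(C)(C)C | intermediate
25 | (2S,3R,5R,6S,7E,9S,10Z)-3-{[(tert-butyldimethylsilyl)oxy]methyl}-1-(2-ethyl-1,3-dioxolan-2-yl)-2-hydroxy-5-{[(4-methoxyphenyl)methoxy]methyl}-7,9-dimethyl-6-[(triethylsilyl)oxy]dodeca-7,10-dien-4-one | C/C=C\[C@H](C)/C=C(\C)[C@@H](O[Si](CC)(CC)CC)[C@@H](COCc1ccc(OC)cc1)C(=O)[C@H](CO[Si](C)(C)C(C)(C)C)[C@@H](O)CC1(CC)OCCO1 | intermediate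
26 | (2S,3R,5R,6S,7E,9S,10Z)-3-{[(tert-butyldimethylsilyl)oxy]methyl}-1-(2-ethyl-1,3-dioxolan-2-yl)-2-hydroxy-5-(hydroxymethyl)-7,9-dimethyl-6-[(triethylsilyl)oxy]dodeca-7,10-dien-4-one | C/C=C\[C@H](C)/C=C(\C)[C@@H](O[Si](CC)(CC)CC)[C@@H](CO)C(=O)[C@H](CO[Si](C)(C)C(C)(C)C)[C@@H](O)CC1(CC)OCCO1 | intermediate
27 | (5S,6R,8R,9S,10E,12S,13Z)-5,9-dihydroxy-6,8-bis(hydroxymethyl)-10,12-dimethylpentadeca-10,13-diene-3,7-dione | C/C=C\[C@H](C)/C=C(\C)[C@@H](O)[C@@H](CO)C(=O)[C@H](CO)[C@@H](O)CC(=O)CC | intermediate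
28 | (5S,6R,8R,9S,10R,11R,12S,13Z)-10,11-epoxy-5,9-dihydroxy-6,8-bis(hydroxymethyl)-10,12-dimethylpentadec-13-ene-3,7-dione (CNP0266199.1) | C/C=C\[C@H](C)[C@H]1O[C@]1(C)[C@@H](O)[C@@H](CO)C(=O)[C@H](CO)[C@@H](O)CC(=O)CC | target

**Count and weak points**
Total step count: 16. Longest linear sequence: 10 steps (steps 5–8 followed by 11–16; the chain through steps 1–4 and 11–16 is equally long).

The three steps most likely to fail:

Step 13 (the proposed new step). The aldehyde may be reduced in competition, the enolate may lose the silyloxy arm by β-elimination, or chelation control may be weak. The fallback uses known chemistry, sets out from 23 and comes back to the route at 25. SmI2 in THF/MeOH at −78 °C cleaves the benzoate reductively and gives (4R,5S,6E,8S,9Z)-1-[(tert-butyldimethylsilyl)oxy]-4-{[(4-methoxyphenyl)methoxy]methyl}-6,8-dimethyl-5-[(triethylsilyl)oxy]undeca-6,9-dien-3-one F1. This ketone is enolised on its CH2 side with Sn(OTf)2 and Et3N in CH2Cl2 at −78 °C to the chelated (Z)-enolate of divalent tin. Addition of 20 then gives 25 by the same facial argument.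

Step 16. On the unprotected polyol, competing hydroxyl groups or hemiketal forms could erode the facial selectivity, and the polar product may be hard to recover. The fallback sets out from 25 and comes back at 28, with the epoxidation moved ahead of the last deprotections. Pyridinium p-toluenesulfonate in acetone/H2O at 40 °C removes the dioxolane and the triethylsilyl ether but keeps the primary silyl ether, giving (5S,6R,8R,9S,10E,12S,13Z)-6-{[(tert-butyldimethylsilyl)oxy]methyl}-5,9-dihydroxy-8-{[(4-methoxyphenyl)methoxy]methyl}-10,12-dimethylpentadeca-10,13-diene-3,7-dione F2. Buffered mCPBA at −20 °C, directed by the C9 hydroxyl on this lipophilic substrate, gives (5S,6R,8R,9S,10R,11R,12S,13Z)-6-{[(tert-butyldimethylsilyl)oxy]methyl}-10,11-epoxy-5,9-dihydroxy-8-{[(4-methoxyphenyl)methoxy]methyl}-10,12-dimethylpentadec-13-ene-3,7-dione F3. DDQ gives (5S,6R,8R,9S,10R,11R,12S,13Z)-6-{[(tert-butyldimethylsilyl)oxy]methyl}-10,11-epoxy-5,9-dihydroxy-8-(hydroxymethyl)-10,12-dimethylpentadec-13-ene-3,7-dione F4. HF·pyridine buffered with pyridine in THF at 0 °C then gives 28, so the epoxide never meets a strong acid.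

Step 4. The formyl ylide needs heat, and aldehyde 8 can epimerise at the future C12 or slip into conjugation. The fallback sets out from 6 and comes back at 9. Alcohol 6 is oxidised as before to 8, which reacts at room temperature with ethyl 2-(triphenyl-λ5-phosphanylidene)propanoate in CH2Cl2 to give ethyl (2E,4S,5Z)-2,4-dimethylhepta-2,5-dienoate F5. iBu2AlH at −78 °C reduces it to (2E,4S,5Z)-2,4-dimethylhepta-2,5-dien-1-ol F6, and MnO2 in CH2Cl2 oxidises this allylic alcohol to 9.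

**Further compounds**
F1 | step 13 | (4R,5S,6E,8S,9Z)-1-[(tert-butyldimethylsilyl)oxy]-4-{[(4-methoxyphenyl)methoxy]methyl}-6,8-dimethyl-5-[(triethylsilyl)oxy]undeca-6,9-dien-3-one | C/C=C\[C@H](C)/C=C(\C)[C@@H](O[Si](CC)(CC)CC)[C@@H](COCc1ccc(OC)cc1)C(=O)CCO[Si](C)(C)C(C)(C)C
F2 | step 16 | (5S,6R,8R,9S,10E,12S,13Z)-6-{[(tert-butyldimethylsilyl)oxy]methyl}-5,9-dihydroxy-8-{[(4-methoxyphenyl)methoxy]methyl}-10,12-dimethylpentadeca-10,13-diene-3,7-dione | C/C=C\[C@H](C)/C=C(\C)[C@@H](O)[C@@H](COCc1ccc(OC)cc1)C(=O)[C@H](CO[Si](C)(C)C(C)(C)C)[C@@H](O)CC(=O)CC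
F3 | step 16 | (5S,6R,8R,9S,10R,11R,12S,13Z)-6-{[(tert-butyldimethylsilyl)oxy]methyl}-10,11-epoxy-5,9-dihydroxy-8-{[(4-methoxyphenyl)methoxy]methyl}-10,12-dimethylpentadec-13-ene-3,7-dione | C/C=C\[C@H](C)[C@H]1O[C@]1(C)[C@@H](O)[C@@H](COCc1ccc(OC)cc1)C(=O)[C@H](CO[Si](C)(C)C(C)(C)C)[C@@H](O)CC(=O)CC
F4 | step 16 | (5S,6R,8R,9S,10R,11R,12S,13Z)-6-{[(tert-butyldimethylsilyl)oxy]methyl}-10,11-epoxy-5,9-dihydroxy-8-(hydroxymethyl)-10,12-dimethylpentadec-13-ene-3,7-dione | C/C=C\[C@H](C)[C@H]1O[C@]1(C)[C@@H](O)[C@@H](CO)C(=O)[C@H](CO[Si](C)(C)C(C)(C)C)[C@@H](O)CC(=O)CC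
F5 | step 4 | ethyl (2E,4S,5Z)-2,4-dimethylhepta-2,5-dienoate | C/C=C\[C@H](C)/C=C(\C)C(=O)OCC
F6 | step 4 | (2E,4S,5Z)-2,4-dimethylhepta-2,5-dien-1-ol | C/C=C\[C@H](C)/C=C(\C)CO
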